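**Retrosynthetic overview**
1. Locants (target): ring A (cycloheptanone) C1(=O)–C2(OH)–C3–C4–C5(CH3)–C6–C7; ring B (cyclohexane) C3–C4–C5–C8–C9–C10; ring C (oxane) C2–C3–C10–C11(CH3)2–O12–C13; C1'=C2' is the vinyl group on C6 (C2' carries the ester oxygen); the acetonyl group is on C7.
2. End game: the (E)-enol ester C2'–O is made last by copper-mediated C–O coupling of an (E)-alkenyltrifluoroborate with 3-methylbut-2-enoic acid; boron comes from cross-metathesis of a C6 vinyl group, the acetonyl group from hydration of a C7 propargyl group.
3. Key disconnection C6–C1' (together with C7–CH2): one-pot conjugate vinylation and enolate propargylation of a tricyclic enone. Enabling feature: in ring A the C1 ketone lies between fully substituted C2 and C7, so a C6=C7 double bond makes C6 the β-carbon of a bridged cyclohept-2-enone whose only possible enolate is the C7 one and whose exo face (anti to the C8–C9–C10 bridge of ring B) is open.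
4. The enone comes from a bicyclo[4.3.1] β-keto ester: ring C by acid lactonisation of the C13 ester onto the isopropenyl group (lactone later reduced to the ether), C2–OH by β-dicarbonyl hydroxylation, the C4 oxygen removed by Barton–McCombie deoxygenation.
5. Order of ring formation: ring B is bought ((5R)-dihydrocarvone), ring A is closed by a Dieckmann condensation bridging C5 and C3, ring C is closed next; C5 is set by axial Michael addition, C3 by epimerisation during ring closure.

Key step: step 11

Assumption: commercial (+)-dihydrocarvone is the 5R compound as a mixture of epimers at its methyl-bearing carbon; both epimers give the same enolate in step 1.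

**Step 1**
Reactants: 1 (5R)-dihydrocarvone; 2 methyl acrylate
Product: 3 methyl 3-[(1R,4R)-1-methyl-2-oxo-4-(prop-1-en-2-yl)cyclohexyl]propanoate
Conditions: KOt-Bu (0.15 equiv), t-BuOH/THF, 0 → 23 °C
Reagents that add atoms: methyl acrylate 2, C=CC(=O)OC
Why: Base-catalysed Michael addition under equilibrating conditions goes through the more substituted enolate, and axial attack on the enolate half-chair with the isopropenyl group equatorial should place the new chain cis to it, setting the quaternary C5 centre.

**Step 2**
Reactants: 3; 4 tert-butyl bromoacetate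
Product: 5 tert-butyl 2-[(3R,6R)-3-(3-methoxy-3-oxopropyl)-3-methyl-2-oxo-6-(prop-1-en-2-yl)cyclohexyl]acetate (epimers at the new centre, target C3; the epimer with the arm trans to isopropenyl is drawn)
Conditions: lithium diisopropylamide (1.1 equiv), THF, −78 °C; 4 (1.3 equiv), DMPU, −78 → −30 °C; aq. NH4Cl
Reagents that add atoms: tert-butyl bromoacetate 4, BrCC(=O)OC(C)(C)C
Why: Kinetic ketone deprotonation can only occur at C3 because C5 is quaternary, and the enolate is alkylated (enolate alkylation) by the reactive α-bromo ester; the configuration at C3 (expected trans to isopropenyl) does not matter because it is corrected in step 3.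

**Step 3**
Reactants: 5
Product: 6 tert-butyl 6-methyl-3,10-dioxo-9-(prop-1-en-2-yl)bicyclo[4.3.1]decane-2-carboxylate (rings A and B; in target locants ketones at C1 and C4, ester C13 on C2; C2 epimers and enol)
Conditions: KOt-Bu (2.5 equiv), THF, 0 → 23 °C; then AcOH
Reagents that add atoms: none
Why: Dieckmann condensation under reversible conditions: C3 epimerises through the C4 enolate, only the epimer with the C3 arm cis to the axial C5 chain can cyclise by attack of the C2 ester enolate on the methyl ester (C1), and deprotonation of the resulting β-keto ester drives the closure of ring A, fixing C3 cis to the C5–C6 bond and to the isopropenyl group.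

**Step 4**
Reactants: 6
Product: 7 tricyclic diketo lactone (rings A, B and C; ketones at C1 and C4; δ-lactone C13(=O)–O12–C11; C2–H epimers and enol)
Conditions: CF3CO2H/CH2Cl2 (1:4), 0 → 23 °C
Reagents that add atoms: none
Why: Acid-mediated lactonisation: Markovnikov protonation of the isopropenyl group gives the tertiary C11 cation, which is captured by the carbonyl oxygen of the tert-butyl ester (C2 equilibrates through the enol to the reacting epimer) with loss of 2-methylpropene, closing ring C cis-fused at C3–C10.

**Step 5**
Reactants: 7
Product: 9 C4 carbinol of diketo lactone 7 (C4 configuration not defined), via sodium enolate 8 (not isolated)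
Conditions: NaH (1.1 equiv), THF, 0 °C; then NaBH4 (2 equiv), EtOH, 0 → 23 °C; 1 M HCl
Reagents that add atoms: none
Why: Chemoselective hydride reduction: the β-keto lactone is masked as its sodium enolate, so borohydride should reduce only the isolated C4 ketone, and the configuration of the new carbinol is irrelevant because this oxygen is removed in step 8.

**Step 6**
Reactants: 9
Product: 10 2,4-dihydroxy keto lactone (C2–OH on the exo face)
Conditions: dimethyldioxirane (1.2 equiv, acetone solution), CH2Cl2, −20 → 0 °C
Reagents that add atoms: dimethyldioxirane, CC1(C)OO1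
Why: Electrophilic α-hydroxylation of a β-dicarbonyl compound (epoxidation of the C1=C2 enol and ring opening): oxygen should be delivered to the exo face of C2, anti to the C8–C9–C10 bridge, which sets the C2 carbinol centre.

**Step 7**
Reactants: 10
Product: 11 C4 O-(imidazol-1-ylcarbonothioyl) derivative of 10
Conditions: 1,1'-thiocarbonyldiimidazole (3 equiv), DMAP (0.3 equiv), ClCH2CH2Cl, 80 °C
Reagents that add atoms: 1,1'-thiocarbonyldiimidazole, S=C(n1ccnc1)n1ccnc1
Why: Thioacylation of the secondary C4 alcohol gives the thiocarbamate needed for radical deoxygenation, while the tertiary C2 alcohol is too hindered to react.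

**Step 8**
Reactants: 11
Product: 12 4-deoxy keto lactone (C1 ketone, C2–OH, C13 lactone, C4 = CH2)
Conditions: Bu3SnH (2 equiv), AIBN (0.2 equiv), toluene, 110 °C
Reagents that add atoms: none
Why: Barton–McCombie deoxygenation: the stannyl radical adds to C=S, β-scission releases the secondary C4 radical, and this abstracts hydrogen from the tin hydride.

**Step 9**
Reactants: 12
Product: 13 tricyclic diol ether (C1–OH of undefined configuration, C2–OH, ring C as oxane with C13 = CH2)
Conditions: NaBH4 (6 equiv), BF3·OEt2 (8 equiv), THF, 0 → 65 °C; aq. NaOH
Reagents that add atoms: none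
Why: Borane and boron trifluoride reduce a lactone of a tertiary alcohol to the cyclic ether (hydride addition, ionisation to the oxocarbenium ion, second hydride addition), and the C1 ketone is reduced to the carbinol at the same time, its configuration being irrelevant.

**Step 10**
Reactants: 13
Product: 15 tricyclic enone (2R,3S,5S,10R; C1 ketone, C6=C7, C2–OH), via α-hydroxy ketone 14 (not isolated)
Conditions: 2-iodoxybenzoic acid (4 equiv), DMSO, 23 °C then 75 °C
Reagents that add atoms: none
Why: 2-Iodoxybenzoic acid should oxidise the secondary C1 alcohol of the diol without glycol cleavage and then dehydrogenate the ketone through its C7 enol, the only enol possible, to give the enone.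

**Step 11**
Reactants: 15; 16 vinylmagnesium bromide; 17 propargyl bromide
Product: 19 C6-vinyl C7-propargyl ketone (vinyl on the exo face of C6; prop-2-ynyl on C7 trans to it), via bromomagnesium enolate 18 (not isolated)
Conditions: 16 (5 equiv), CuI (2.5 equiv), THF/Me2S, −78 → −40 °C; then HMPA, 17 (6 equiv), −40 → 0 °C; aq. NH4Cl
Reagents that add atoms: vinylmagnesium bromide 16, C=C[Mg]Br; propargyl bromide 17, C#CCBr
Why: The vinyl cuprate formed from 16 and CuI adds to the s-trans enone by π-complexation, oxidative addition at C6 and reductive elimination, which forms C6–C1' and leaves the bromomagnesium enolate 18, regiodefined at C1=C7 because C2 is fully substituted; 18 is then C-alkylated in the same flask by 17. The closest known reaction type is the organocopper conjugate addition and enolate trapping sequence (three-component vicinal dialkylation) of cycloalkenones. No ring is closed in this step. C6 is set by attack on the exo face of ring A, anti to the C8–C9–C10 bridge of ring B, and C7 is set by approach of the electrophile anti to the new C6 vinyl group, giving the trans relationship that should also be the more stable one at this epimerisable centre. The step needs 1,4- over 1,2-addition and C- over O-alkylation: the soft cuprate and the hindered C1 carbonyl should secure the first, the reactive propargylic bromide in a dipolar aprotic co-solvent the second, and the C2 alkoxide formed by the first equivalent of 16 should be too hindered to be alkylated.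

**Step 12**
Reactants: 19
Product: 20 diketone (C7 2-oxopropyl, C6 vinyl)
Conditions: Ph3PAuNTf2 (2 mol %), H2O (5 equiv), 1,4-dioxane, 60 °C
Reagents that add atoms: water, O
Why: Gold-catalysed Markovnikov hydration of the terminal alkyne (π-activation by monovalent gold, attack of water at the internal carbon, protodeauration, tautomerisation) should give the methyl ketone without touching the vinyl group.

**Step 13**
Reactants: 20; 21 vinylboronic acid pinacol ester
Product: 22 (E)-alkenylboronic acid pinacol ester (C6–CH=CH–B(pin))
Conditions: 21 (5 equiv), second-generation Hoveyda–Grubbs catalyst RuCl2(H2IMes)(=CH-C6H4-2-O-i-Pr) (10 mol %), CH2Cl2, 40 °C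
Reagents that add atoms: vinylboronic acid pinacol ester 21, C=CB1OC(C)(C)C(C)(C)O1
Why: Olefin cross-metathesis of the monosubstituted alkene with excess vinylboronate should give the alkenylboronate as the thermodynamically favoured E isomer, which sets the C1'=C2' geometry.

**Step 14**
Reactants: 22
Product: 23 potassium (E)-alkenyltrifluoroborate
Conditions: KHF2 (4.5 equiv), MeOH/H2O, 23 °C
Reagents that add atoms: potassium hydrogen difluoride, [K+].F.[F-]
Why: Exchange of the pinacol ligand by fluoride (boronate to trifluoroborate conversion) gives the salt that transmetalates readily to copper, and the alkene geometry is not touched.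

**Step 15**
Reactants: 23; 24 3-methylbut-2-enoic acid
Product: 25 CNP0237201.2 (target; 2R,3S,5S,6S,7S,10R in the locants above; E enol ester)
Conditions: 24 (2 equiv), CuBr (10 mol %), DMAP (20 mol %), 4 Å molecular sieves, O2 (1 atm), CH2Cl2, 40 °C
Reagents that add atoms: 3-methylbut-2-enoic acid 24, CC(C)=CC(=O)O
Why: Chan–Lam-type oxidative coupling: transmetalation of the alkenyl group to copper, oxidation to a trivalent copper carboxylate and C–O reductive elimination should form the enol ester with retention of the E geometry, and the free acid is used so that the 3-methylbut-2-enoyl unit cannot deconjugate through a ketene.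

**Compound list**
1 | (5R)-dihydrocarvone, (5R)-2-methyl-5-(prop-1-en-2-yl)cyclohexan-1-one | CC(=C)[C@@H]1CCC(C)C(=O)C1 | starting material
2 | methyl acrylate | C=CC(=O)OC | starting material
3 | methyl 3-[(1R,4R)-1-methyl-2-oxo-4-(prop-1-en-2-yl)cyclohexyl]propanoate | CC(=C)[C@@H]1CC[C@@](C)(C(=O)C1)CCC(=O)OC | intermediate
4 | tert-butyl bromoacetate | BrCC(=O)OC(C)(C)C | starting material
5 | tert-butyl 2-[(3R,6R)-3-(3-methoxy-3-oxopropyl)-3-methyl-2-oxo-6-(prop-1-en-2-yl)cyclohexyl]acetate (arm trans to isopropenyl drawn) | CC(=C)[C@@H]1CC[C@@](C)(C(=O)[C@H]1CC(=O)OC(C)(C)C)CCC(=O)OC | intermediate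
6 | tert-butyl 6-methyl-3,10-dioxo-9-(prop-1-en-2-yl)bicyclo[4.3.1]decane-2-carboxylate (C2 not defined) | CC(=C)[C@@H]1CC[C@]2(C)CCC(=O)C(C(=O)OC(C)(C)C)[C@H]1C2=O | intermediate
7 | tricyclic diketo lactone (ketones C1 and C4, lactone C13; C2 not defined) | O=C1CC[C@@]2(C)CC[C@@H]3[C@H](C2=O)C1C(=O)OC3(C)C | intermediate
8 | sodium enolate of 7 (C1–O enolate, C1=C2) | [Na+].[O-]C=1CC[C@@]2(C)CC[C@@H]3[C@H](C2=O)C=1C(=O)OC3(C)C | intermediate
9 | C4 carbinol of 7 (C4 and C2 not defined) | O=C1CC[C@@]2(C)CC[C@@H]3[C@H](C2O)C1C(=O)OC3(C)C | intermediate
10 | 2,4-dihydroxy keto lactone (C2–OH exo; C4 not defined) | O=C1CC[C@@]2(C)CC[C@@H]3[C@H](C2O)[C@@]1(O)C(=O)OC3(C)C | intermediate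
11 | C4 O-(imidazol-1-ylcarbonothioyl) derivative of 10 | O=C1CC[C@@]2(C)CC[C@@H]3[C@H](C2OC(=S)n2ccnc2)[C@@]1(O)C(=O)OC3(C)C | intermediate
12 | 4-deoxy keto lactone (C1 ketone, C2–OH, C13 lactone) | O=C1CC[C@@]2(C)CC[C@@H]3[C@H](C2)[C@@]1(O)C(=O)OC3(C)C | intermediate
13 | tricyclic diol ether (C1–OH not defined, C2–OH, ring C oxane) | OC1CC[C@@]2(C)CC[C@@H]3[C@H](C2)[C@@]1(O)COC3(C)C | intermediate
14 | tricyclic α-hydroxy ketone (C1 ketone, C2–OH) | O=C1CC[C@@]2(C)CC[C@@H]3[C@H](C2)[C@@]1(O)COC3(C)C | intermediate
15 | tricyclic enone (2R,3S,5S,10R; C1 ketone, C6=C7, C2–OH) | O=C1C=C[C@@]2(C)CC[C@@H]3[C@H](C2)[C@@]1(O)COC3(C)C | intermediate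
16 | vinylmagnesium bromide | C=C[Mg]Br | starting material
17 | propargyl bromide (3-bromoprop-1-yne) | C#CCBr | starting material
18 | bromomagnesium enolate (C1–O–MgBr, C1=C7, C6 vinyl, C2–O–MgBr) | Br[Mg]OC1=C[C@H](C=C)[C@@]2(C)CC[C@@H]3[C@H](C2)[C@@]1(O[Mg]Br)COC3(C)C | intermediate
19 | C6-vinyl C7-(prop-2-ynyl) ketone | O=C1[C@@H](CC#C)[C@H](C=C)[C@@]2(C)CC[C@@H]3[C@H](C2)[C@@]1(O)COC3(C)C | intermediate
20 | C6-vinyl C7-(2-oxopropyl) diketone | O=C1[C@@H](CC(C)=O)[C@H](C=C)[C@@]2(C)CC[C@@H]3[C@H](C2)[C@@]1(O)COC3(C)C | intermediate
21 | vinylboronic acid pinacol ester (2-ethenyl-4,4,5,5-tetramethyl-1,3,2-dioxaborolane) | C=CB1OC(C)(C)C(C)(C)O1 | starting material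
22 | (E)-alkenylboronic acid pinacol ester at C6 | O=C1[C@@H](CC(C)=O)[C@H](/C=C/B4OC(C)(C)C(C)(C)O4)[C@@]2(C)CC[C@@H]3[C@H](C2)[C@@]1(O)COC3(C)C | intermediate
23 | potassium (E)-alkenyltrifluoroborate at C6 | O=C1[C@@H](CC(C)=O)[C@H](/C=C/[B-](F)(F)F)[C@@]2(C)CC[C@@H]3[C@H](C2)[C@@]1(O)COC3(C)C.[K+] | intermediate
24 | 3-methylbut-2-enoic acid | CC(C)=CC(=O)O | starting material
25 | CNP0237201.2 | CC(=O)C[C@@H]1C(=O)[C@]2(O)COC(C)(C)[C@@H]3CC[C@@](C)(C[C@@H]32)[C@H]1/C=C/OC(=O)C=C(C)C | target

**Step count and risk**
Total step count: 15. Longest linear sequence: 15 steps (from 1).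

Steps most likely to fail:

- **Step 3.** Ring closure may run through the competing six-membered Claisen mode (C3 ketone enolate onto the methyl ester) or end in retro-Claisen opening, so that the bridged seven-membered ring A does not form. Fallback: invert the order of ring formation. The route would set out from 5, which would be treated with CF3CO2H/CH2Cl2 first to close ring C. This gives the keto lactone methyl ester F1, whose lactone α-carbon (C2) is more acidic than that of the tert-butyl ester and is held near the C5 arm once C3 has epimerised. KOt-Bu in THF would then epimerise C3 through the C4 enolate and effect the Claisen ring closure onto the methyl ester, and the route is rejoined at 7.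

- **Step 11.** Transfer of the vinyl group to the hindered β-carbon may lose to 1,2-addition, and the enolate may give O-alkylation or allenyl products, so that the two bonds are not formed cleanly in one flask. Fallback: make the two bonds by different chemistry and separately. From 15, rhodium-catalysed conjugate addition of potassium vinyltrifluoroborate ([RhCl(cod)]2, Et3N, dioxane/H2O, 80 °C) would give the C6-vinyl ketone F2. Deprotonation at C7, the only enolisable position, with lithium diisopropylamide (2.2 equiv, THF, −78 °C) and alkylation with 17 would rejoin the route at 19.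

- **Step 13.** The vinyl group on the congested C6 may fail to enter the metathesis cycle, so that self-metathesis of the boronate and catalyst decay prevail. Fallback: cleave the alkene and rebuild it by olefination. From 20, ozonolysis (O3, CH2Cl2, −78 °C; Me2S) would give the C6 carbaldehyde F3. Chromium-mediated boryl olefination of the aldehyde in the presence of the ketones (Takai-type; CrCl2, LiI, (dichloromethyl)boronic acid pinacol ester, THF) would give the E alkenylboronate and rejoin the route at 22.

**Further compounds**
F1 | step 3 | keto lactone methyl ester (rings B and C closed, ring A open; C3 arm as formed from the drawn epimer of 5) | COC(=O)CC[C@@]1(C)CC[C@@H]2[C@H](CC(=O)OC2(C)C)C1=O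
F2 | step 11 | C6-vinyl ketone (C7 = CH2) | O=C1C[C@H](C=C)[C@@]2(C)CC[C@@H]3[C@H](C2)[C@@]1(O)COC3(C)C
F3 | step 13 | C6 carbaldehyde of diketone 20 | O=C1[C@@H](CC(C)=O)[C@H](C=O)[C@@]2(C)CC[C@@H]3[C@H](C2)[C@@]1(O)COC3(C)C
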